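**Remark on the chemistry.** Carotenoid numbering is used: ring A is C1–C6 with C2=C3 and C4=C5, ring B is primed with C4'=C5' and the 3'-oxygen. The given SMILES corresponds to 3'S. Crocetindial is taken as purchasable. Carbinol and ring sp3 centres that later become sp2 are carried as mixtures. All polyenes are handled under argon, in the dark and on base-deactivated supports.

## Retrosynthetic overview

1. Target ⇐ its 3'-TBS ether (fluoride) ⇐ thermal cis/trans equilibration of the crude retro tridecaene.
2. Retro tridecaene ⇐ C40 8,8'-diol in the normal register by reductive 1,16-elimination. The strategy rests on C7–C8 and C7'–C8' being single bonds between the ring-ylidene carbons (C6=C7 on the C2=C3/C4=C5 diene ring A, C6'=C7' on the C4'=C5' ring B) and the C8-to-C8' octaene, which is crocetindial plus two electrons.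
3. Diol ⇐ crocetindial + ring B dienol triflate (C7'–C8', first) + ring A trienol triflate (C7–C8, second) by two Nozaki–Hiyama–Kishi additions.
4. Ring B triflate ⇐ (S)-phorenol TBS ether (sulfonium ylide epoxide, Meinwald shift, dienolate triflation) ⇐ ketoisophorone by asymmetric transfer hydrogenation; ring A triflate ⇐ safranal.
5. No ring is formed: ring B is bought as ketoisophorone and ring A as safranal. Assembly order is ring B + chain, then ring A, then the register shift.

Key step: step 9

## Route

Step 1
Reactants: 1 ketoisophorone (2,6,6-trimethylcyclohex-2-ene-1,4-dione)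
Product: 2 (S)-phorenol [(4S)-4-hydroxy-2,6,6-trimethylcyclohex-2-en-1-one]
Conditions: RuCl[(S,S)-TsDPEN](p-cymene) (0.5 mol%), i-PrOH, rt
Reagents that add atoms: none
Why: Noyori asymmetric transfer hydrogenation reduces only the C4 carbonyl (flanked by CH and CH2), the C1 carbonyl being shielded by the gem-dimethyl and C2-methyl groups; with the alkenyl group in the role of the aryl group of an aryl alkyl ketone the (S,S) complex should give the (S) carbinol, and the (R,R) complex would be used if the configuration check showed the opposite sense.

Step 2
Reactants: 2 (S)-phorenol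
Product: 3 (S)-phorenol TBS ether [(4S)-4-(tert-butyldimethylsilyloxy)-2,6,6-trimethylcyclohex-2-en-1-one]
Conditions: TBSCl, imidazole, DMF, rt
Reagents that add atoms: tert-butyldimethylsilyl chloride, CC(C)(C)[Si](C)(C)Cl
Why: Standard silylation of an unhindered secondary allylic alcohol; the stereocentre is not involved.

Step 3
Reactants: 3 (S)-phorenol TBS ether; 4 trimethylsulfonium iodide
Product: 6 spiro vinyl epoxide (both epimers at the spiro carbon), via dimethylsulfonium methylide 5 (not isolated)
Conditions: 4 (1.5 equiv), n-BuLi (1.4 equiv), THF, −10 °C; then 3, −10 °C → rt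
Reagents that add atoms: trimethylsulfonium iodide (compound 4), C[S+](C)C.[I-]
Why: Corey–Chaykovsky epoxidation, in which the small unstabilised sulfonium ylide adds 1,2 to the hindered enone carbonyl and the betaine closes to the oxirane; the ketone has no alpha-hydrogen, both faces may be attacked because the spiro centre is destroyed in step 4, and C4 is untouched.

Step 4
Reactants: 6 spiro vinyl epoxide
Product: 7 3-silyloxy-alpha-cyclocitral [(4S)-4-(tert-butyldimethylsilyloxy)-2,6,6-trimethylcyclohex-2-ene-1-carbaldehyde, both epimers at C1 = C6']
Conditions: BF3·OEt2 (0.2 equiv), CH2Cl2, −78 °C, 10 min; Et3N quench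
Reagents that add atoms: none
Why: Meinwald rearrangement, in which the C–O bond at the tertiary allylic spiro carbon ionises and a 1,2-hydride shift from the oxirane CH2 gives the aldehyde (only hydrogens can migrate, so no ring expansion); the new C6' centre may be a mixture because it becomes sp2 in step 5, and any conjugated beta-cyclocitral isomer would give the same dienolate.

Step 5
Reactants: 7 3-silyloxy-alpha-cyclocitral
Product: 9 ring B dienol triflate {[(4S)-4-(tert-butyldimethylsilyloxy)-2,6,6-trimethylcyclohex-2-en-1-ylidene]methyl triflate with the triflate on the gem-dimethyl side}, via potassium dienolate 8 (not isolated)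
Conditions: KHMDS (1.1 equiv), THF, −78 °C, 15 min; N-(5-chloropyridin-2-yl)triflimide, −78 → −40 °C
Reagents that add atoms: N-(5-chloropyridin-2-yl)bis(trifluoromethanesulfonyl)imide, O=S(=O)(N(c1ccc(Cl)cn1)S(=O)(=O)C(F)(F)F)C(F)(F)F
Why: Enol triflate formation by deprotonation of the doubly activated C6'–H (alpha to the aldehyde and allylic) and O-sulfonylation of the dienolate; the oxygen should settle between the geminal methyls and away from the in-plane C5' methyl, the low temperature keeps loss of silanolate from C3' slow, and a minor geometric isomer is tolerated because C6'=C7' is equilibrated in step 10.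

Step 6
Reactants: 9 ring B dienol triflate; 10 crocetindial (all-E 2,6,11,15-tetramethylhexadeca-2,4,6,8,10,12,14-heptaenedial, 3 equiv)
Product: 12 C30 hydroxy-heptaenal (16-hydroxy-2,6,11,15-tetramethyl-17-[ring B ylidene]heptadeca-2,4,6,8,10,12,14-heptaenal; both epimers at C8'), via dienylchromium dichloride 11 (not isolated)
Conditions: CrCl2 (4 equiv), NiCl2 (2 mol%), DMF–THF, rt, dark; aq sodium serinate work-up; Et3N-deactivated silica
Reagents that add atoms: none
Why: Nozaki–Hiyama–Kishi reaction, in which zerovalent nickel inserts into the C–OTf bond, the alkenyl group passes to trivalent chromium and the alkenylchromium adds only to an aldehyde, forming C7'–C8'; the excess of dial favours the mono-adduct (unreacted dial is recovered), and C8' needs no control because it becomes sp2 in step 9.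

Step 7
Reactants: 13 safranal
Product: 15 ring A trienol triflate [(2,6,6-trimethylcyclohexa-2,4-dien-1-ylidene)methyl triflate with the triflate on the gem-dimethyl side], via potassium trienolate 14 (not isolated)
Conditions: t-BuOK (1.05 equiv), THF–DMPU, −40 °C, 30 min; N-(5-chloropyridin-2-yl)triflimide, −78 → −30 °C
Reagents that add atoms: N-(5-chloropyridin-2-yl)bis(trifluoromethanesulfonyl)imide, O=S(=O)(N(c1ccc(Cl)cn1)S(=O)(=O)C(F)(F)F)C(F)(F)F
Why: Enol triflate formation from an extended enolate, in which reversible deprotonation (proton shuttling through t-BuOH) should funnel any cross-conjugated dienolate from the C5 methyl into the linearly conjugated trienolate formed by loss of a C2 proton; O-sulfonylation then fixes the C2=C3/C4=C5/C6=C7 triene with the oxygen away from the in-plane C5 methyl.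

Step 8
Reactants: 12 C30 hydroxy-heptaenal; 15 ring A trienol triflate (3 equiv)
Product: 17 C40 8,8'-diol in the normal register (1-[ring A ylidene]-18-[ring B ylidene]-3,7,12,16-tetramethyloctadeca-3,5,7,9,11,13,15-heptaene-2,17-diol; mixture at C8 and C8'), via trienylchromium dichloride 16 (not isolated)
Conditions: CrCl2 (8 equiv), NiCl2 (2 mol%), DMF–THF, rt, dark; aq sodium serinate work-up; Et3N-deactivated silica, used at once
Reagents that add atoms: none
Why: Second Nozaki–Hiyama–Kishi addition forms C7–C8; the organochromium reagent tolerates the free C8' hydroxyl and the silyl ether, the excess of triflate drives the valuable aldehyde to full conversion, and all four carbinol diastereomers converge in step 9.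

Step 9
Reactants: 17 C40 8,8'-diol
Product: 18 retro tridecaene 3'-TBS ether as the mixture of double-bond isomers formed in the elimination
Conditions: TiCl3 (8 equiv), LiAlH4 (4 equiv), THF, 0 °C → reflux, then 0 °C; 1,8-bis(dimethylamino)naphthalene; 17 in THF added slowly, 0 °C → rt, dark, Ar; filtration through basic alumina
Reagents that add atoms: none
Why: Proposed new method: the low-valent titanium slurry turns both hydroxyls into titanium alkoxides, and cleavage of one C–O bond (say C8–O) leaves a radical, or after one more electron an anion, delocalised over C8, C10, C12, C14, C15', C13', C11' and C9' (and over C6, C4 and C2 of ring A); C9' is beta to the remaining C8'–O–Ti bond, so that oxygen leaves as titanium oxide and the closed-shell polyene forms, the seven chain double bonds being replaced by eight (C8=C9, C10=C11, C12=C13, C14=C15, C15'=C14', C13'=C12', C11'=C10', C9'=C8') that join the ring A triene and the ring B diene into one tridecaene. The closest known reaction type is the reductive elimination of 2-ene-1,4-diols, 2,4-diene-1,6-diols and triene-1,8-diols to polyenes with TiCl3/LiAlH4 (and the older Kuhn–Winterstein variants with P2I4 or sodium amalgam on diols and dibenzoates), stretched here from a 1,8 to a 1,16 span, and the end-to-end dihydro reduction of polyene diacids by trivalent titanium indicates that electrons can travel through such a chain. No ring is closed and no stereocentre is created; both epimers at C8 and at C8' converge because these carbons become trigonal, and C3' is not touched. The step must cleave only the C8–O and C8'–O bonds: they are the only titanium-bound oxygens on the relay, whereas the 3'-oxygen, although beta to C4', is a silyl ether that does not bind titanium and is a poor leaving group. The amine base keeps the medium non-acidic, so that no cation arises at C6 or C8 that could solvolyse the carbinols or trigger a methyl shift and aromatisation of the gem-dimethyl ring A. The new double bonds arise from s-trans single bonds and should be mainly E, and any cis bonds, including those at C6=C7 and C6'=C7', are removed in step 10.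

Step 10
Reactants: 18 retro tridecaene 3'-TBS ether (isomer mixture)
Product: 19 all-trans retro tridecaene 3'-TBS ether (C8 and C8' on the gem-dimethyl side of C6=C7 and C6'=C7')
Conditions: heptane–toluene, 85 °C, Ar, dark; crystallisation
Reagents that add atoms: none
Why: Thermal cis–trans equilibration of a long polyene, in which the low rotation barriers of a tridecaene let cis bonds relax to the least strained isomer, with C8–H and C8'–H between the geminal methyls and not against the in-plane C5 and C5' methyls; no sigmatropic hydrogen shift is available because the ring dienes have no suitably placed allylic hydrogen.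

Step 11
Reactants: 19 all-trans retro tridecaene 3'-TBS ether
Product: 20 CNP0202479.1
Conditions: TBAF, AcOH (1:1), THF, 0 °C → rt, dark; pH 7 work-up; crystallisation
Reagents that add atoms: none
Why: Fluoride desilylation under buffered, non-acidic conditions frees the 3'-hydroxyl without ionising this allylic position, which would otherwise give a cation conjugated with the tridecaene and loss of water; the C3' configuration is retained because only the Si–O bond is cleaved.

## Compound list

1 | ketoisophorone | CC1=CC(=O)CC(C)(C)C1=O | starting material
2 | (S)-phorenol, (4S)-4-hydroxy-2,6,6-trimethylcyclohex-2-en-1-one | O=C1C(C)=C[C@@H](O)CC1(C)C | intermediate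
3 | (S)-phorenol TBS ether | O=C1C(C)=C[C@@H](O[Si](C)(C)C(C)(C)C)CC1(C)C | intermediate
4 | trimethylsulfonium iodide | C[S+](C)C.[I-] | starting material
5 | dimethylsulfonium methylide | C[S+](C)[CH2-] | intermediate (not isolated)
6 | spiro vinyl epoxide, (6S)-6-(tert-butyldimethylsilyloxy)-4,8,8-trimethyl-1-oxaspiro[2.5]oct-4-ene, both epimers at the spiro carbon | C1OC12C(C)=C[C@@H](O[Si](C)(C)C(C)(C)C)CC2(C)C | intermediate
7 | 3-silyloxy-alpha-cyclocitral, (4S)-4-(tert-butyldimethylsilyloxy)-2,6,6-trimethylcyclohex-2-ene-1-carbaldehyde, both epimers at C1 | O=CC1C(C)=C[C@@H](O[Si](C)(C)C(C)(C)C)CC1(C)C | intermediate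
8 | potassium dienolate of 7 | [K+].[O-]/C=C1/C(C)=C[C@@H](O[Si](C)(C)C(C)(C)C)CC1(C)C | intermediate (not isolated)
9 | ring B dienol triflate | FC(F)(F)S(=O)(=O)O/C=C1/C(C)=C[C@@H](O[Si](C)(C)C(C)(C)C)CC1(C)C | intermediate
10 | crocetindial (all-E C20 heptaenedial) | O=C/C(C)=C/C=C/C(C)=C/C=C/C=C(C)/C=C/C=C(C)/C=O | starting material
11 | ring B dienylchromium dichloride | Cl[Cr](Cl)/C=C1/C(C)=C[C@@H](O[Si](C)(C)C(C)(C)C)CC1(C)C | intermediate (not isolated)
12 | C30 hydroxy-heptaenal, both epimers at C8' | O=C/C(C)=C/C=C/C(C)=C/C=C/C=C(C)/C=C/C=C(C)/C(O)/C=C1/C(C)=C[C@@H](O[Si](C)(C)C(C)(C)C)CC1(C)C | intermediate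
13 | safranal | CC1=C(C=O)C(C)(C)CC=C1 | starting material
14 | potassium trienolate of safranal | CC1=CC=CC(C)(C)\C1=C/[O-].[K+] | intermediate (not isolated)
15 | ring A trienol triflate | CC1=CC=CC(C)(C)\C1=C/OS(=O)(=O)C(F)(F)F | intermediate
16 | ring A trienylchromium dichloride | CC1=CC=CC(C)(C)\C1=C/[Cr](Cl)Cl | intermediate (not isolated)
17 | C40 8,8'-diol, normal register, mixture at C8 and C8' | CC1=CC=CC(C)(C)\C1=C/C(O)/C(C)=C/C=C/C(C)=C/C=C/C=C(C)/C=C/C=C(C)/C(O)/C=C1/C(C)=C[C@@H](O[Si](C)(C)C(C)(C)C)CC1(C)C | intermediate
18 | retro tridecaene 3'-TBS ether, mixture of double-bond isomers | CC1=CC=CC(C)(C)C1=CC=C(C)C=CC=C(C)C=CC=CC(C)=CC=CC(C)=CC=C1C(C)=C[C@@H](O[Si](C)(C)C(C)(C)C)CC1(C)C | intermediate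
19 | all-trans retro tridecaene 3'-TBS ether | CC1=CC=CC(C)(C)\C1=C/C=C(C)/C=C/C=C(C)/C=C/C=C/C(C)=C/C=C/C(C)=C/C=C1/C(C)=C[C@@H](O[Si](C)(C)C(C)(C)C)CC1(C)C | intermediate
20 | CNP0202479.1 | CC1=CC=CC(C)(C)\C1=C/C=C(C)/C=C/C=C(C)/C=C/C=C/C(C)=C/C=C/C(C)=C/C=C1/C(C)=C[C@@H](O)CC1(C)C | target

## Step count and risks

Total step count: 11. Longest linear sequence: 10 steps (steps 1–6 and 8–11, from ketoisophorone); step 7 is a one-step branch from safranal.

Steps most likely to fail:

**1. Step 9 (Proposed new method).** The electron relay over sixteen carbons may stall after the first C–O cleavage. The delocalised radical may then dimerise or pick up hydrogen, giving a mono-ol or dihydro polyene, or the Lewis-acidic slurry may ionise the carbinols.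

Fallback: a non-reductive register shift by the known acid dehydration of a polyene monocarbinol (the anhydro-retinol and retro-dehydrocarotene type). It sets out from safranal 13, crocetindial 10 and triflate 9 and returns at 18.
- Safranal 13 is reduced with NaBH4/CeCl3 to safranol F1, which with PPh3·HBr gives the phosphonium bromide F2.
- NaOMe converts F2 into the ylide F3, and its Wittig reaction with excess crocetindial 10 forms C7=C8 as a double bond and gives the C30 3,4-didehydro-apocarotenal F4.
- Nozaki–Hiyama–Kishi addition of triflate 9 (CrCl2, catalytic NiCl2, through 11) to F4 gives the C40 8'-carbinol F5, which carries a single chain oxygen.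
- Brief treatment of F5 with pyridinium p-toluenesulfonate in CH2Cl2 at low temperature ionises C8'–O. The cation spans C8' to C3, and loss of the C2 proton shifts the nine chain and two ring A double bonds into the retro register, giving 18 before step 10.

**2. Step 8.** Divalent chromium may transfer electrons to the polyenal, leading to pinacol coupling or dihydro reduction. The trivalent chromium salts may also ionise the doubly allylic C8' carbinol during a slow addition.

Fallback: a preformed organolithium added at low temperature. It sets out from 15 and 12 and returns at 17.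
- Triflate 15 is stannylated with Me3SnSnMe3, Pd(PPh3)4 and LiCl in THF to the trienylstannane F6.
- Tin–lithium exchange with MeLi at −78 °C gives the trienyllithium F7.
- An excess of F7 (the first equivalent is spent on the hydroxyl) is added to 12 at −78 °C and quenched with buffer to give diol 17.

**3. Step 5.** The dienolate may expel silanolate from C3' before it is trapped. This vinylogous beta-elimination would lead to safranal with loss of the stereocentre.

Fallback: an alkenyl iodide made without any enolate (Barton vinyl iodide synthesis). It sets out from 7 and returns at 12.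
- Aldehyde 7 is condensed with hydrazine hydrate (Et3N, EtOH) to the hydrazone F8.
- Iodine and 1,1,3,3-tetramethylguanidine in THF at 0 °C convert F8 into the ring B dienyl iodide F9.
- F9 takes the place of 9 in the Nozaki–Hiyama–Kishi addition to crocetindial 10 (CrCl2, catalytic NiCl2, through 11) to give 12.

## Further compounds

F1 | step 9 | safranol, (2,6,6-trimethylcyclohexa-1,3-dien-1-yl)methanol | CC1=C(CO)C(C)(C)CC=C1
F2 | step 9 | [(2,6,6-trimethylcyclohexa-1,3-dien-1-yl)methyl]triphenylphosphonium bromide | CC1=C(C[P+](c2ccccc2)(c2ccccc2)c2ccccc2)C(C)(C)CC=C1.[Br-]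
F3 | step 9 | ylide of F2 | CC1=C(C=P(c2ccccc2)(c2ccccc2)c2ccccc2)C(C)(C)CC=C1
F4 | step 9 | C30 3,4-didehydro-apocarotenal (normal register) | CC1=C(/C=C/C(C)=C/C=C/C(C)=C/C=C/C=C(C)/C=C/C=C(C)/C=O)C(C)(C)CC=C1
F5 | step 9 | C40 8'-carbinol, mixture at C8' | CC1=C(/C=C/C(C)=C/C=C/C(C)=C/C=C/C=C(C)/C=C/C=C(C)/C(O)/C=C2/C(C)=C[C@@H](O[Si](C)(C)C(C)(C)C)CC2(C)C)C(C)(C)CC=C1
F6 | step 8 | ring A trienyl trimethylstannane | CC1=CC=CC(C)(C)\C1=C/[Sn](C)(C)C
F7 | step 8 | ring A trienyllithium | CC1=CC=CC(C)(C)\C1=C/[Li]
F8 | step 5 | hydrazone of 7 | NN=CC1C(C)=C[C@@H](O[Si](C)(C)C(C)(C)C)CC1(C)C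
F9 | step 5 | ring B dienyl iodide | I/C=C1/C(C)=C[C@@H](O[Si](C)(C)C(C)(C)C)CC1(C)C
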